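**Plan**

1. Labdane numbering is used: ring A = C1–C5 and C10; ring B = C5–C10; C19 is the CH2O carbon on C4; the side chain C11–C16 sits on C9.
2. Retrosynthesis: cut the C19–O acyl bond; take the side-chain diene back to a C13 methyl ketone and C11=C12 back to a C11 aldehyde; then cut C8–C9 and C5–C10 together; then C6–C7 (cross-metathesis) and C3–C4 (allylic alkylation).
3. Enabling feature: ring B is a six-membered carbocycle whose C8 carries oxygen and whose C9 carries C11. With a C6=C7 bond it is the adduct of the 1-oxygenated diene C5=C6–C7=C8(O) and the formyl-activated alkene C9=C10. The C1–C3 chain joining C10 to C4–C5 makes this one intramolecular Diels–Alder event that closes rings A and B together.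
4. Forward: two fragments give the acyclic chain C11–C9=C10–C1–C2–C3–C4–C5=C6–C7=C8 (steps 6–11); rings A and B form in step 12; side chain, C19 alcohol and ester follow.
5. Stereochemistry: C4 comes from a copper-catalysed asymmetric SN2′ alkylation; C5, C8, C9 and C10 all come from step 12 (alkene geometries 9E, 5E, 7Z; endo transition state; diene face set by C4).

Key step: step 12

Remark on the chemistry: pent-4-en-2-ol (14) is used as the racemate because its carbinol carbon becomes the C8 carbonyl in step 8, and in step 6 the ligand antipode that delivers the 2S ester is taken.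

**Route**

Step 1
Reactants: 1 methyl (2E)-3,7-dimethylocta-2,6-dienoate (methyl geranate)
Product: 3 methyl (2E)-3-methyl-6-oxohex-2-enoate, via epoxide 2 (not isolated)
Conditions: mCPBA, CH2Cl2, 0 °C; then H5IO6, THF/H2O, 0 °C to rt
Reagents that add atoms: mCPBA (3-chloroperbenzoic acid), O=C(OO)c1cccc(Cl)c1
Why: The electron-rich 6,7-alkene should be epoxidised in preference to the conjugated 2,3-alkene (Prilezhaev epoxidation), and periodic acid should open and cleave the epoxide to the aldehyde and acetone without touching the (2E)-enoate.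

Step 2
Reactants: 3 methyl (2E)-3-methyl-6-oxohex-2-enoate
Product: 4 methyl (2E)-6-hydroxy-3-methylhex-2-enoate
Conditions: NaBH4, MeOH, 0 °C
Reagents that add atoms: none
Why: Borohydride reduction is chemoselective for the aldehyde; the β,β-disubstituted enoate is inert.

Step 3
Reactants: 4 methyl (2E)-6-hydroxy-3-methylhex-2-enoate
Product: 5 methyl (2E)-6-iodo-3-methylhex-2-enoate
Conditions: I2, PPh3, imidazole, CH2Cl2, 0 °C to rt
Reagents that add atoms: iodine, II
Why: Appel-type iodination of the primary alcohol through the alkoxyphosphonium salt and SN2 displacement by iodide.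

Step 4
Reactants: 6 tert-butyl 2-bromopropanoate; 7 glycolaldehyde dimer (2,5-dihydroxy-1,4-dioxane)
Product: 10 tert-butyl (2E)-4-hydroxy-2-methylbut-2-enoate, via phosphonium bromide 8 (not isolated), via phosphorane 9 (not isolated)
Conditions: PPh3, sat. aq NaHCO3, rt
Reagents that add atoms: none
Why: One-pot aqueous Wittig reaction; the stabilised α-methyl ylide formed in the flask should give the (E)-trisubstituted enoate with the free hydroxyl tolerated.

Step 5
Reactants: 10 tert-butyl (2E)-4-hydroxy-2-methylbut-2-enoate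
Product: 11 tert-butyl (2E)-4-[(diethoxyphosphoryl)oxy]-2-methylbut-2-enoate
Conditions: ClP(O)(OEt)2, pyridine, DMAP (cat.), CH2Cl2, 0 °C
Reagents that add atoms: diethyl chlorophosphate, CCOP(=O)(Cl)OCC
Why: O-Phosphorylation of the primary allylic alcohol installs the leaving group needed for SN2′ alkylation.

Step 6
Reactants: 5 methyl (2E)-6-iodo-3-methylhex-2-enoate; 11 tert-butyl (2E)-4-[(diethoxyphosphoryl)oxy]-2-methylbut-2-enoate
Product: 13 1-tert-butyl 8-methyl (2S,6E)-2-ethenyl-2,6-dimethyloct-6-enedioate, via dialkylzinc 12 (not isolated)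
Conditions: 5, Et2Zn (neat), CuI (0.3 mol %), 50 °C, then volatiles removed in vacuo; then 11, (CuOTf)2·C6H6 (5 mol %), chiral pyridinyl-imine dipeptide ligand (10 mol %), THF, −15 °C; aq NH4Cl
Reagents that add atoms: none
Why: Iodine–zinc exchange gives the functionalised dialkylzinc, and copper-catalysed enantioselective SN2′ allylic alkylation of the γ-phosphoryloxy α-methyl enoate (a known route to α,α-disubstituted β,γ-unsaturated esters) should set the quaternary C4 as 2S by catalyst control of the alkene face, the conjugated enoate of the zinc reagent being inert.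

Step 7
Reactants: 13 1-tert-butyl 8-methyl (2S,6E)-2-ethenyl-2,6-dimethyloct-6-enedioate; 14 pent-4-en-2-ol (racemic)
Product: 15 1-tert-butyl 8-methyl (2S,6E)-2-[(1E)-4-hydroxypent-1-en-1-yl]-2,6-dimethyloct-6-enedioate (both carbinol epimers)
Conditions: 14 (5 equiv), second-generation Hoveyda–Grubbs catalyst RuCl2(H2IMes)(=CH–C6H4-2-O-i-Pr) (5 mol %), CH2Cl2, 40 °C
Reagents that add atoms: none
Why: Olefin cross-metathesis: the hindered vinyl group on C4 cannot homodimerise and should couple with the excess unhindered partner to the (E)-alkene on steric grounds, while the conjugated β,β-disubstituted enoate alkene is inert to the ruthenium carbene, so ring closure onto C10 should not compete.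

Step 8
Reactants: 15 1-tert-butyl 8-methyl (2S,6E)-2-[(1E)-4-hydroxypent-1-en-1-yl]-2,6-dimethyloct-6-enedioate
Product: 16 1-tert-butyl 8-methyl (2S,6E)-2,6-dimethyl-2-[(1E)-4-oxopent-1-en-1-yl]oct-6-enedioate
Conditions: Dess–Martin periodinane, NaHCO3, CH2Cl2, 0 °C to rt
Reagents that add atoms: none
Why: Buffered periodinane oxidation converges both carbinol epimers to the β,γ-unsaturated methyl ketone without moving the C5=C6 bond into conjugation.

Step 9
Reactants: 16 1-tert-butyl 8-methyl (2S,6E)-2,6-dimethyl-2-[(1E)-4-oxopent-1-en-1-yl]oct-6-enedioate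
Product: 17 1-tert-butyl 8-methyl (2S,6E)-2,6-dimethyl-2-{(1E,3Z)-4-[(triethylsilyl)oxy]penta-1,3-dien-1-yl}oct-6-enedioate
Conditions: Et3SiOTf, Et3N, CH2Cl2, −78 °C
Reagents that add atoms: triethylsilyl trifluoromethanesulfonate, CC[Si](CC)(CC)OS(=O)(=O)C(F)(F)F
Why: Soft enolisation should remove the doubly activated C7–H (α to the carbonyl and allylic) to give the conjugated dienol ether, with (Z)-geometry at C7=C8 (oxygen cis to C6) because the C7 vinyl group prefers to lie trans to the C8 methyl group, as is usual for silyl enol ethers of methyl ketones.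

Step 10
Reactants: 17 1-tert-butyl 8-methyl (2S,6E)-2,6-dimethyl-2-{(1E,3Z)-4-[(triethylsilyl)oxy]penta-1,3-dien-1-yl}oct-6-enedioate
Product: 18 tert-butyl (2S,6E)-8-hydroxy-2,6-dimethyl-2-{(1E,3Z)-4-[(triethylsilyl)oxy]penta-1,3-dien-1-yl}oct-6-enoate
Conditions: i-Bu2AlH (2.2 equiv), CH2Cl2, −78 °C; aq potassium sodium tartrate
Reagents that add atoms: none
Why: 1,2-Reduction of the methyl enoate to the allylic alcohol; the tert-butyl ester on the quaternary carbon and the silyl dienol ether should survive at −78 °C with a non-acidic work-up.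

Step 11
Reactants: 18 tert-butyl (2S,6E)-8-hydroxy-2,6-dimethyl-2-{(1E,3Z)-4-[(triethylsilyl)oxy]penta-1,3-dien-1-yl}oct-6-enoate
Product: 19 tert-butyl (2S,6E)-2,6-dimethyl-8-oxo-2-{(1E,3Z)-4-[(triethylsilyl)oxy]penta-1,3-dien-1-yl}oct-6-enoate
Conditions: MnO2, CH2Cl2, rt
Reagents that add atoms: none
Why: Neutral heterogeneous allylic oxidation gives the (E)-enal with retention of alkene geometry and is compatible with the silyl dienol ether.

Step 12
Reactants: 19 tert-butyl (2S,6E)-2,6-dimethyl-8-oxo-2-{(1E,3Z)-4-[(triethylsilyl)oxy]penta-1,3-dien-1-yl}oct-6-enoate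
Product: 20 tert-butyl (1S,4aS,5R,6R,8aR)-5-formyl-1,4a,6-trimethyl-6-[(triethylsilyl)oxy]-1,2,3,4,4a,5,6,8a-octahydronaphthalene-1-carboxylate
Conditions: toluene (0.01 M), BHT (5 mol %), 120 °C, sealed base-washed tube
Reagents that add atoms: none
Why: Concerted, asynchronous intramolecular [4+2] cycloaddition (type 1 intramolecular Diels–Alder reaction of a 1,7,9-decatriene; the closest known class is the thermal cyclisation of 1-silyloxydienes onto terminally activated (E)-enals), in which the C5–C10 bond is the more advanced and C8–C9 follows in the same transition state. Ring B is closed as the cyclohexene of the cycloaddition from the diene C5=C6–C7=C8 and the alkene C9=C10, and ring A is closed through the same C5–C10 bond as the six-membered tether ring C10–C1–C2–C3–C4–C5 (fused mode, exo at both π systems, tether anti to the diene). C9 and C10 follow from suprafacial addition to the (E)-alkene (C11 cis to the C10 methyl), C5 and C8 from suprafacial addition to the (5E,7Z)-diene (C4 and the C8 methyl outside, silyloxy inside), and the trans ring fusion with the C8 oxygen anti to C11 from the endo-formyl transition state with a chair-like tether. The absolute sense comes from C4: in that chair the methyl group should sit pseudo-equatorial and anti to the forming C5–C10 bond, while the smaller, planar, electron-withdrawing ester takes the pseudo-axial place syn to the incoming C10 methyl, so only one diene face is used. The step needs endo over exo and one diene face over the other; the formyl secondary-orbital preference, the fixed alkene geometries and the allylic quaternary centre should secure them, and dilute, base-washed, radical-inhibited conditions keep the silyl dienol ether intact.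

Step 13
Reactants: 20 tert-butyl (1S,4aS,5R,6R,8aR)-5-formyl-1,4a,6-trimethyl-6-[(triethylsilyl)oxy]-1,2,3,4,4a,5,6,8a-octahydronaphthalene-1-carboxylate; 21 1-(triphenyl-λ5-phosphanylidene)propan-2-one
Product: 22 tert-butyl (1S,4aS,5R,6R,8aR)-1,4a,6-trimethyl-5-[(1E)-3-oxobut-1-en-1-yl]-6-[(triethylsilyl)oxy]-1,2,3,4,4a,5,6,8a-octahydronaphthalene-1-carboxylate
Conditions: toluene, 100 °C
Reagents that add atoms: none
Why: Wittig reaction with a stabilised ylide should give the (E)-enone, and the base-free conditions avoid epimerisation at C9 and β-elimination of the C8 silyloxy group.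

Step 14
Reactants: 22 tert-butyl (1S,4aS,5R,6R,8aR)-1,4a,6-trimethyl-5-[(1E)-3-oxobut-1-en-1-yl]-6-[(triethylsilyl)oxy]-1,2,3,4,4a,5,6,8a-octahydronaphthalene-1-carboxylate
Product: 23 tert-butyl (1S,4aS,5R,6R,8aR)-1,4a,6-trimethyl-5-(3-oxobutyl)-6-[(triethylsilyl)oxy]decahydronaphthalene-1-carboxylate
Conditions: H2 (3 atm), 10% Pd/C, EtOAc, rt
Reagents that add atoms: none
Why: Heterogeneous hydrogenation should saturate both the conjugated C11=C12 and the ring C6=C7 alkenes; no stereocentre is made or touched, and ketone, ester and silyl ether are inert.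

Step 15
Reactants: 23 tert-butyl (1S,4aS,5R,6R,8aR)-1,4a,6-trimethyl-5-(3-oxobutyl)-6-[(triethylsilyl)oxy]decahydronaphthalene-1-carboxylate
Product: 25 tert-butyl (1S,4aS,5R,6R,8aR)-1,4a,6-trimethyl-6-[(triethylsilyl)oxy]-5-{3-[(trifluoromethanesulfonyl)oxy]but-3-en-1-yl}decahydronaphthalene-1-carboxylate, via lithium enolate 24 (not isolated)
Conditions: LiN(i-Pr)2 (LDA), THF, −78 °C; then N-(5-chloropyridin-2-yl)-N-(trifluoromethanesulfonyl)trifluoromethanesulfonamide, −78 to 0 °C
Reagents that add atoms: N-(5-chloropyridin-2-yl)-N-(trifluoromethanesulfonyl)trifluoromethanesulfonamide, FC(F)(F)S(=O)(=O)N(c1ccc(Cl)cn1)S(=O)(=O)C(F)(F)F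
Why: Kinetic deprotonation of the methyl ketone at the less hindered methyl group and O-triflation of the terminal enolate should give the 1,1-disubstituted alkenyl triflate.

Step 16
Reactants: 25 tert-butyl (1S,4aS,5R,6R,8aR)-1,4a,6-trimethyl-6-[(triethylsilyl)oxy]-5-{3-[(trifluoromethanesulfonyl)oxy]but-3-en-1-yl}decahydronaphthalene-1-carboxylate
Product: 26 tert-butyl (1S,4aS,5R,6R,8aR)-1,4a,6-trimethyl-5-(3-methylidenepent-4-en-1-yl)-6-[(triethylsilyl)oxy]decahydronaphthalene-1-carboxylate
Conditions: CH2=CHSnBu3, Pd(PPh3)4 (5 mol %), LiCl, THF, 65 °C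
Reagents that add atoms: tributyl(vinyl)stannane, C=C[Sn](CCCC)(CCCC)CCCC
Why: Stille coupling of the alkenyl triflate with the vinylstannane builds the 2-substituted buta-1,3-diene under neutral conditions.

Step 17
Reactants: 26 tert-butyl (1S,4aS,5R,6R,8aR)-1,4a,6-trimethyl-5-(3-methylidenepent-4-en-1-yl)-6-[(triethylsilyl)oxy]decahydronaphthalene-1-carboxylate
Product: 27 [(1S,4aS,5R,6R,8aR)-1,4a,6-trimethyl-5-(3-methylidenepent-4-en-1-yl)-6-[(triethylsilyl)oxy]decahydronaphthalen-1-yl]methanol
Conditions: LiAlH4, THF, 0 °C to reflux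
Reagents that add atoms: none
Why: Hydride reduction of the hindered axial tert-butyl ester gives the C19 primary alcohol; the diene and the silyl ether are inert.

Step 18
Reactants: 27 [(1S,4aS,5R,6R,8aR)-1,4a,6-trimethyl-5-(3-methylidenepent-4-en-1-yl)-6-[(triethylsilyl)oxy]decahydronaphthalen-1-yl]methanol
Product: 28 (1R,2R,4aR,5S,8aS)-5-(hydroxymethyl)-2,5,8a-trimethyl-1-(3-methylidenepent-4-en-1-yl)decahydronaphthalen-2-ol
Conditions: Bu4NF, THF, rt to 40 °C
Reagents that add atoms: none
Why: Fluoride cleaves the tertiary triethylsilyl ether without acid, so the tertiary alcohol and the diene are not put at risk.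

Step 19
Reactants: 28 (1R,2R,4aR,5S,8aS)-5-(hydroxymethyl)-2,5,8a-trimethyl-1-(3-methylidenepent-4-en-1-yl)decahydronaphthalen-2-ol; 29 (2E)-3-(4-methoxyphenyl)prop-2-enoic acid
Product: 30 [(1S,4aS,5R,6R,8aR)-6-hydroxy-1,4a,6-trimethyl-5-(3-methylidenepent-4-en-1-yl)decahydronaphthalen-1-yl]methyl (2E)-3-(4-methoxyphenyl)prop-2-enoate (target)
Conditions: EDC·HCl, DMAP, CH2Cl2, rt
Reagents that add atoms: none
Why: Steglich esterification should acylate only the primary C19 alcohol, since the tertiary C8 alcohol does not react under these conditions.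

**Compound list**

1 | methyl (2E)-3,7-dimethylocta-2,6-dienoate (methyl geranate) | COC(=O)/C=C(\C)CCC=C(C)C | starting material
2 | methyl (2E)-5-(3,3-dimethyloxiran-2-yl)-3-methylpent-2-enoate (racemic epoxide) | COC(=O)/C=C(\C)CCC1OC1(C)C | intermediate
3 | methyl (2E)-3-methyl-6-oxohex-2-enoate | COC(=O)/C=C(\C)CCC=O | intermediate
4 | methyl (2E)-6-hydroxy-3-methylhex-2-enoate | COC(=O)/C=C(\C)CCCO | intermediate
5 | methyl (2E)-6-iodo-3-methylhex-2-enoate | COC(=O)/C=C(\C)CCCI | intermediate
6 | tert-butyl 2-bromopropanoate (racemic) | CC(Br)C(=O)OC(C)(C)C | starting material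
7 | glycolaldehyde dimer (2,5-dihydroxy-1,4-dioxane) | OC1COC(O)CO1 | starting material
8 | (1-tert-butoxy-1-oxopropan-2-yl)triphenylphosphonium bromide | CC(C(=O)OC(C)(C)C)[P+](c1ccccc1)(c1ccccc1)c1ccccc1.[Br-] | intermediate
9 | tert-butyl 2-(triphenyl-λ5-phosphanylidene)propanoate | CC(C(=O)OC(C)(C)C)=P(c1ccccc1)(c1ccccc1)c1ccccc1 | intermediate
10 | tert-butyl (2E)-4-hydroxy-2-methylbut-2-enoate | OC/C=C(\C)C(=O)OC(C)(C)C | intermediate
11 | tert-butyl (2E)-4-[(diethoxyphosphoryl)oxy]-2-methylbut-2-enoate | CCOP(=O)(OCC)OC/C=C(\C)C(=O)OC(C)(C)C | intermediate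
12 | bis[(4E)-6-methoxy-4-methyl-6-oxohex-4-en-1-yl]zinc | COC(=O)/C=C(\C)CCC[Zn]CCC/C(C)=C/C(=O)OC | intermediate
13 | 1-tert-butyl 8-methyl (2S,6E)-2-ethenyl-2,6-dimethyloct-6-enedioate | COC(=O)/C=C(\C)CCC[C@@](C)(C=C)C(=O)OC(C)(C)C | intermediate
14 | pent-4-en-2-ol (racemic) | CC(O)CC=C | starting material
15 | 1-tert-butyl 8-methyl (2S,6E)-2-[(1E)-4-hydroxypent-1-en-1-yl]-2,6-dimethyloct-6-enedioate (both carbinol epimers) | COC(=O)/C=C(\C)CCC[C@@](C)(/C=C/CC(C)O)C(=O)OC(C)(C)C | intermediate
16 | 1-tert-butyl 8-methyl (2S,6E)-2,6-dimethyl-2-[(1E)-4-oxopent-1-en-1-yl]oct-6-enedioate | COC(=O)/C=C(\C)CCC[C@@](C)(/C=C/CC(C)=O)C(=O)OC(C)(C)C | intermediate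
17 | 1-tert-butyl 8-methyl (2S,6E)-2,6-dimethyl-2-{(1E,3Z)-4-[(triethylsilyl)oxy]penta-1,3-dien-1-yl}oct-6-enedioate | COC(=O)/C=C(\C)CCC[C@@](C)(/C=C/C=C(/C)O[Si](CC)(CC)CC)C(=O)OC(C)(C)C | intermediate
18 | tert-butyl (2S,6E)-8-hydroxy-2,6-dimethyl-2-{(1E,3Z)-4-[(triethylsilyl)oxy]penta-1,3-dien-1-yl}oct-6-enoate | OC/C=C(\C)CCC[C@@](C)(/C=C/C=C(/C)O[Si](CC)(CC)CC)C(=O)OC(C)(C)C | intermediate
19 | tert-butyl (2S,6E)-2,6-dimethyl-8-oxo-2-{(1E,3Z)-4-[(triethylsilyl)oxy]penta-1,3-dien-1-yl}oct-6-enoate | O=C/C=C(\C)CCC[C@@](C)(/C=C/C=C(/C)O[Si](CC)(CC)CC)C(=O)OC(C)(C)C | intermediate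
20 | tert-butyl (1S,4aS,5R,6R,8aR)-5-formyl-1,4a,6-trimethyl-6-[(triethylsilyl)oxy]-1,2,3,4,4a,5,6,8a-octahydronaphthalene-1-carboxylate | O=C[C@@H]1[C@@]2(C)CCC[C@](C)(C(=O)OC(C)(C)C)[C@@H]2C=C[C@@]1(C)O[Si](CC)(CC)CC | intermediate
21 | 1-(triphenyl-λ5-phosphanylidene)propan-2-one | CC(=O)C=P(c1ccccc1)(c1ccccc1)c1ccccc1 | starting material
22 | tert-butyl (1S,4aS,5R,6R,8aR)-1,4a,6-trimethyl-5-[(1E)-3-oxobut-1-en-1-yl]-6-[(triethylsilyl)oxy]-1,2,3,4,4a,5,6,8a-octahydronaphthalene-1-carboxylate | CC(=O)/C=C/[C@@H]1[C@@]2(C)CCC[C@](C)(C(=O)OC(C)(C)C)[C@@H]2C=C[C@@]1(C)O[Si](CC)(CC)CC | intermediate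
23 | tert-butyl (1S,4aS,5R,6R,8aR)-1,4a,6-trimethyl-5-(3-oxobutyl)-6-[(triethylsilyl)oxy]decahydronaphthalene-1-carboxylate | CC(=O)CC[C@@H]1[C@@]2(C)CCC[C@](C)(C(=O)OC(C)(C)C)[C@@H]2CC[C@@]1(C)O[Si](CC)(CC)CC | intermediate
24 | lithium enolate of 23 at the terminal methyl carbon | [Li]OC(=C)CC[C@@H]1[C@@]2(C)CCC[C@](C)(C(=O)OC(C)(C)C)[C@@H]2CC[C@@]1(C)O[Si](CC)(CC)CC | intermediate
25 | tert-butyl (1S,4aS,5R,6R,8aR)-1,4a,6-trimethyl-6-[(triethylsilyl)oxy]-5-{3-[(trifluoromethanesulfonyl)oxy]but-3-en-1-yl}decahydronaphthalene-1-carboxylate | C=C(OS(=O)(=O)C(F)(F)F)CC[C@@H]1[C@@]2(C)CCC[C@](C)(C(=O)OC(C)(C)C)[C@@H]2CC[C@@]1(C)O[Si](CC)(CC)CC | intermediate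
26 | tert-butyl (1S,4aS,5R,6R,8aR)-1,4a,6-trimethyl-5-(3-methylidenepent-4-en-1-yl)-6-[(triethylsilyl)oxy]decahydronaphthalene-1-carboxylate | C=CC(=C)CC[C@@H]1[C@@]2(C)CCC[C@](C)(C(=O)OC(C)(C)C)[C@@H]2CC[C@@]1(C)O[Si](CC)(CC)CC | intermediate
27 | [(1S,4aS,5R,6R,8aR)-1,4a,6-trimethyl-5-(3-methylidenepent-4-en-1-yl)-6-[(triethylsilyl)oxy]decahydronaphthalen-1-yl]methanol | C=CC(=C)CC[C@@H]1[C@@]2(C)CCC[C@](C)(CO)[C@@H]2CC[C@@]1(C)O[Si](CC)(CC)CC | intermediate
28 | (1R,2R,4aR,5S,8aS)-5-(hydroxymethyl)-2,5,8a-trimethyl-1-(3-methylidenepent-4-en-1-yl)decahydronaphthalen-2-ol | C=CC(=C)CC[C@@H]1[C@@]2(C)CCC[C@](C)(CO)[C@@H]2CC[C@@]1(C)O | intermediate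
29 | (2E)-3-(4-methoxyphenyl)prop-2-enoic acid | COc1ccc(/C=C/C(=O)O)cc1 | starting material
30 | [(1S,4aS,5R,6R,8aR)-6-hydroxy-1,4a,6-trimethyl-5-(3-methylidenepent-4-en-1-yl)decahydronaphthalen-1-yl]methyl (2E)-3-(4-methoxyphenyl)prop-2-enoate | C=CC(=C)CC[C@@H]1[C@@]2(C)CCC[C@](C)(COC(=O)/C=C/c3ccc(OC)cc3)[C@@H]2CC[C@@]1(C)O | target

**Step count**

Total: 19 steps. Longest linear sequence: 17 steps (steps 1–3, then 6–19).

**Steps most likely to fail**

Step 12. The cycloaddition may be too slow at a temperature the silyl dienol ether tolerates, so that silyl migration or hydrolysis competes, and endo and facial selectivity may erode on heating. The fallback sets out from 19 and comes back at 20. It replaces the thermal pericyclic closure by a Lewis-acid-mediated polar annulation: 19 is treated with Me2AlCl (1.1 equiv) in CH2Cl2 at −78 °C. Coordination at the formyl oxygen should trigger vinylogous Mukaiyama–Michael attack of C5 on C10, and the aluminium enolate should then close C8–C9 onto the silyl oxocarbenium ion in a Mukaiyama aldol step, with silicon staying on the C8 oxygen. This gives 20 directly; no new compound is made (F0). Because this path is stepwise, the C8 configuration is then set in the aldol closure and would need to be checked.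

Step 6. Iodine–zinc exchange may be incomplete and alkyl transfer from the functionalised dialkylzinc sluggish, leading to ethyl transfer, linear SN2 substitution or low enantioselectivity. The fallback sets out from 5 and comes back at 13. Commercial tiglic acid is converted with LiN(i-Pr)2 (2.2 equiv) in THF/DMPU into its dienolate dianion and alkylated at the α-carbon with 5, giving racemic 2-ethenyl-8-methoxy-2,6-dimethyl-8-oxooct-6-enoic acid F1. Classical resolution by fractional crystallisation of its 1-phenylethylamine salt, followed by acidification, gives (2S,6E)-2-ethenyl-8-methoxy-2,6-dimethyl-8-oxooct-6-enoic acid F2 and leaves (2R,6E)-2-ethenyl-8-methoxy-2,6-dimethyl-8-oxooct-6-enoic acid F3 in the mother liquor. Esterification of F2 with tert-butyl 2,2,2-trichloroacetimidate and catalytic BF3·OEt2 returns 13.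

Step 7. Initiation at the vinyl group on the quaternary carbon may be slow, so that partner homodimerisation, alkene isomerisation by ruthenium hydrides and catalyst decay outrun productive cross-metathesis. The fallback sets out from 13 and comes back at 16. Lemieux–Johnson cleavage (OsO4 cat., NaIO4, 2,6-lutidine, dioxane/H2O) of the vinyl group, with the electron-poor conjugated alkene spared, gives 1-tert-butyl 8-methyl (2S,6E)-2-formyl-2,6-dimethyloct-6-enedioate F4. Takai olefination (CrCl2, CHI3, THF, 0 °C) gives 1-tert-butyl 8-methyl (2S,6E)-2-[(E)-2-iodoethenyl]-2,6-dimethyloct-6-enedioate F5. Palladium-catalysed acetonylation through the tin enolate of acetone (isopropenyl acetate, Bu3SnOMe, PdCl2[P(o-tol)3]2, toluene, 100 °C) then gives the β,γ-unsaturated methyl ketone 16.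

**Further compounds**

F0 | step 12 | none | none
F1 | step 6 | 2-ethenyl-8-methoxy-2,6-dimethyl-8-oxooct-6-enoic acid (racemic, 6E) | COC(=O)/C=C(\C)CCCC(C)(C=C)C(=O)O
F2 | step 6 | (2S,6E)-2-ethenyl-8-methoxy-2,6-dimethyl-8-oxooct-6-enoic acid | COC(=O)/C=C(\C)CCC[C@@](C)(C=C)C(=O)O
F3 | step 6 | (2R,6E)-2-ethenyl-8-methoxy-2,6-dimethyl-8-oxooct-6-enoic acid | COC(=O)/C=C(\C)CCC[C@](C)(C=C)C(=O)O
F4 | step 7 | 1-tert-butyl 8-methyl (2S,6E)-2-formyl-2,6-dimethyloct-6-enedioate | COC(=O)/C=C(\C)CCC[C@@](C)(C=O)C(=O)OC(C)(C)C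
F5 | step 7 | 1-tert-butyl 8-methyl (2S,6E)-2-[(E)-2-iodoethenyl]-2,6-dimethyloct-6-enedioate | COC(=O)/C=C(\C)CCC[C@@](C)(/C=C/I)C(=O)OC(C)(C)C
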